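**Plan**

1. Retrosynthesis (target locants, see remark): the C1 formyl group goes back to CH2OH, the C1–C10 oxirane to a cis C10=C1 olefin, and the CH2OH to a methyl group on a trans C10=C1 olefin, i.e. to an (E,E)-cyclodeca-1,5-diene.
2. Enabling feature: C6=C7 and C10=C1 (the olefin behind the oxirane) flank the C8–C9 σ-bond as a 1,5-diene, and C1 can carry oxygen (methyl ← enol triflate ← enolate). This is the pattern of an oxy-Cope product, so cutting C8–C9 while reconnecting C1–C6 contracts the ten-membered ring to the cyclohexane C1–C6, a 1-vinyl-2-isopropenylcyclohexanol.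
3. The temporary C1–C6 bond is then cut by a retro carbonyl-ene reaction to an open-chain aldehyde. Its C5 carbinol is cut back to a ketone, the C5–C6 bond to a Weinreb amide plus an alkenyl Grignard reagent, and the C3–C4 bond to an auxiliary aldol.
4. Forward: chain C1–C8 assembled (steps 1–7), six-membered ring C1–C6 closed (step 8), vinyl carbinol made (steps 9–10), ring enlarged to the ten-membered ring with enolate triflation (step 11), then methyl, acetates, allylic hydroxylation, oxirane and aldehyde (steps 12–17).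
5. Stereochemistry: C3/C4 from the oxazolidinone aldol; C5 from hydroxyl-directed anti reduction; the temporary centres C6 and C1 from the chair ene transition state and equatorial vinyl addition; 6E from the chair of the [3,3] shift; cis C10=C1 from the [2,3] step of the SeO2 oxidation; C1/C10 of the oxirane from the tartrate.
6. Helpers: the C1–C6 ring bond and the C1 alkoxide exist only to drive the key step; the bond breaks in it and the oxygen leaves as triflate in step 12.

Key step: step 11

Remark: locants Cn in the Why lines are those of the target name (11-oxabicyclo[8.1.0]undec-6-ene: C1 formyl-bearing oxirane carbon, C3/C5 acetoxy, C4 isopropyl, C7 methyl, C10 oxirane CH); they coincide with the chain locants of 7–10, ring positions 1–6 in the names of 11–14 are target C1, C6, C5, C4, C3, C2, and 1 and 2 are taken to be catalogue compounds.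

**Route**

Step 1
Reactants: 1 (4S)-4-benzyl-3-(3-methylbutanoyl)-1,3-oxazolidin-2-one; 2 3-{[tert-butyl(diphenyl)silyl]oxy}propanal
Product: 4 (4S)-4-benzyl-3-[(2S,3R)-5-{[tert-butyl(diphenyl)silyl]oxy}-3-hydroxy-2-(propan-2-yl)pentanoyl]-1,3-oxazolidin-2-one, via dibutylboron Z-enolate 3 (not isolated)
Conditions: Bu2BOTf, iPr2NEt, CH2Cl2, −78 to 0 °C; then 2, −78 to 0 °C; H2O2, MeOH, pH 7 buffer
Reagents that add atoms: none
Why: Evans syn-aldol reaction in which the Z-boron enolate 3 adds through a closed chair transition state on the face opposite the benzyl group, which should set target C4 (S) and C3 (R) as the 2S,3R syn adduct.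

Step 2
Reactants: 4 syn-aldol imide
Product: 5 (2S,3R)-5-{[tert-butyl(diphenyl)silyl]oxy}-3-hydroxy-N-methoxy-N-methyl-2-(propan-2-yl)pentanamide
Conditions: MeNH(OMe)·HCl, AlMe3, CH2Cl2, −20 to 0 °C
Reagents that add atoms: N,O-dimethylhydroxylamine hydrochloride, CNOC.Cl
Why: Aluminium amide transamidation (Weinreb amide formation), assisted by the aluminium alkoxide of the free β-hydroxyl, should release the auxiliary without touching the α-stereocentre.

Step 3
Reactants: 5 Weinreb amide
Product: 6 (5S,6R)-8-{[tert-butyl(diphenyl)silyl]oxy}-6-hydroxy-2-methyl-5-(propan-2-yl)oct-2-en-4-one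
Conditions: 2-methylprop-1-enylmagnesium bromide (3 equiv), THF, 0 °C
Reagents that add atoms: 2-methylprop-1-en-1-ylmagnesium bromide, CC(C)=C[Mg]Br
Why: Grignard addition to a Weinreb amide stops at the chelated tetrahedral intermediate, so the enone is expected without over-addition or epimerisation, the first equivalent being spent on the hydroxyl.

Step 4
Reactants: 6 β-hydroxy enone
Product: 7 (3R,4S,5R)-1-{[tert-butyl(diphenyl)silyl]oxy}-7-methyl-4-(propan-2-yl)oct-6-ene-3,5-diol
Conditions: Me4NBH(OAc)3, MeCN/AcOH, −30 °C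
Reagents that add atoms: none
Why: Evans–Saksena reduction, in which the carbinol-bound acetoxyborohydride delivers hydride intramolecularly through a chair transition state, should give the 1,3-anti diol and so set C5 (R).

Step 5
Reactants: 7 anti-diol
Product: 8 tert-butyl({(3R,4S,5R)-3,5-bis[(4-methoxyphenyl)methoxy]-7-methyl-4-(propan-2-yl)oct-6-en-1-yl}oxy)diphenylsilane
Conditions: NaH, 4-methoxybenzyl chloride, Bu4NI (cat.), DMF, 0 °C to rt
Reagents that add atoms: 4-methoxybenzyl chloride, COc1ccc(CCl)cc1
Why: Williamson etherification protects both secondary hydroxyls as PMB ethers that cannot migrate, survive the organometallic, Lewis acidic and strongly basic steps ahead and are removed oxidatively.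

Step 6
Reactants: 8 bis-PMB silyl ether
Product: 9 (3R,4S,5R)-3,5-bis[(4-methoxyphenyl)methoxy]-7-methyl-4-(propan-2-yl)oct-6-en-1-ol
Conditions: Bu4NF, THF, 0 °C to rt
Reagents that add atoms: none
Why: Fluoride-mediated desilylation should free only the primary alcohol, the PMB ethers being inert.

Step 7
Reactants: 9 primary alcohol
Product: 10 (3R,4S,5R)-3,5-bis[(4-methoxyphenyl)methoxy]-7-methyl-4-(propan-2-yl)oct-6-enal
Conditions: Dess–Martin periodinane, NaHCO3, CH2Cl2, 0 °C to rt
Reagents that add atoms: none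
Why: Dess–Martin oxidation under buffered, non-basic conditions should give the β-alkoxy aldehyde without β-elimination.

Step 8
Reactants: 10 aldehyde
Product: 11 (1S,2R,3S,4S,5R)-3,5-bis[(4-methoxyphenyl)methoxy]-4-(propan-2-yl)-2-(prop-1-en-2-yl)cyclohexan-1-ol
Conditions: Me2AlCl, CH2Cl2, −78 to −20 °C
Reagents that add atoms: none
Why: Intramolecular carbonyl-ene reaction of the citronellal-to-isopulegol kind through a chair transition state with the isopropyl group and the C3 ether equatorial and the allylic C5 ether axial (A(1,3) strain with the cis methyl group), which should place the new isopropenyl group equatorial at C6, cis to the C5 ether; the carbinol configuration at C1 (expected trans to isopropenyl) does not matter because C1 is oxidised next.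

Step 9
Reactants: 11 cyclohexanol
Product: 12 (2S,3S,4S,5R)-3,5-bis[(4-methoxyphenyl)methoxy]-4-(propan-2-yl)-2-(prop-1-en-2-yl)cyclohexan-1-one
Conditions: Dess–Martin periodinane, NaHCO3, CH2Cl2, 0 °C
Reagents that add atoms: none
Why: Dess–Martin oxidation is neutral enough to give the β,γ-unsaturated β-alkoxy ketone without conjugation or loss of the C5 ether, and C6 already carries the thermodynamically preferred equatorial isopropenyl group.

Step 10
Reactants: 12 ketone
Product: 13 (1S,2S,3S,4S,5R)-1-ethenyl-3,5-bis[(4-methoxyphenyl)methoxy]-4-(propan-2-yl)-2-(prop-1-en-2-yl)cyclohexan-1-ol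
Conditions: CH2=CHMgBr, CeCl3, THF, −78 °C
Reagents that add atoms: vinylmagnesium bromide, C=C[Mg]Br
Why: 1,2-Addition of the weakly basic vinylcerium reagent avoids enolisation, and equatorial attack is expected because the axial C5 ether blocks the axial trajectory, giving the axial tertiary alcohol with vinyl and isopropenyl trans-diequatorial.

Step 11
Reactants: 13 divinyl carbinol
Product: 16 (1Z,5E,7R,8S,9R)-7,9-bis[(4-methoxyphenyl)methoxy]-5-methyl-8-(propan-2-yl)cyclodeca-1,5-dien-1-yl trifluoromethanesulfonate, via potassium alkoxide 14 (not isolated), via potassium enolate 15 (not isolated)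
Conditions: KH, 18-crown-6, THF, 0 °C to rt; then Comins' reagent, −78 to 0 °C
Reagents that add atoms: N-(5-chloropyridin-2-yl)bis(trifluoromethanesulfonimide) (Comins' reagent), Clc1ccc(nc1)N(S(=O)(=O)C(F)(F)F)S(=O)(=O)C(F)(F)F
Why: KH deprotonates 13 and the crown-ether-separated potassium alkoxide 14 undergoes a [3,3]-sigmatropic shift (anionic oxy-Cope rearrangement) in which the C1–C6 bond of the cyclohexane breaks while C8–C9 forms between the termini of the isopropenyl and vinyl groups, giving the regiodefined potassium enolate 15, which Comins' reagent O-sulfonylates in the same flask. The closest known reaction type is the anionic oxy-Cope ring expansion of trans-1,2-dialkenylcyclohexanols to (E)-cyclodec-5-enones combined with in situ enolate triflation. The ten-membered carbocycle is closed not by end-to-end cyclisation but by four-atom enlargement of the six-membered ring through a six-membered chair-like pericyclic transition state, the strain of the medium ring being paid for by the conversion of alkoxide into enolate. No stereocentre is created and C3, C4 and C5 are spectators; both new olefin geometries follow from the chair in which the two alkenyl groups are equatorial, so that the ring residues C5 and C2 lie pseudo-equatorial, C6=C7 forms E and the enol double bond C10=C1 forms trans within the ring. The step needs regioselectivity (enolate towards C10, not C2), which the mechanism guarantees, and chemoselectivity against loss of the ether oxygens, secured because the carbanionic carbon C10 has no β-leaving group and the enolate is captured at low temperature before proton transfer can move it to C2.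

Step 12
Reactants: 16 enol triflate
Product: 17 1,1'-{[(1R,2S,3R,4E,8E)-5,9-dimethyl-2-(propan-2-yl)cyclodeca-4,8-diene-1,3-diyl]bis(oxymethylene)}bis(4-methoxybenzene)
Conditions: MeMgBr, Fe(acac)3 (5 mol %), THF/NMP, −30 °C
Reagents that add atoms: methylmagnesium bromide, C[Mg]Br
Why: Iron-catalysed Kumada-type cross-coupling of an alkenyl triflate proceeds with retention of olefin geometry and should give the (E,E)-cyclodeca-1,5-diene carrying the C1 methyl group, which removes the oxygen that drove the key step.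

Step 13
Reactants: 17 bis-PMB ether
Product: 18 (1R,2S,3R,4E,8E)-5,9-dimethyl-2-(propan-2-yl)cyclodeca-4,8-diene-1,3-diol
Conditions: DDQ, CH2Cl2/pH 7 buffer, 0 °C
Reagents that add atoms: none
Why: Oxidative PMB cleavage by DDQ (benzylic hydride abstraction, then hydrolysis of the oxocarbenium ion) is near neutral when buffered and should leave the acid-sensitive 1,5-diene untouched.

Step 14
Reactants: 18 diol
Product: 19 (1R,2S,3R,4E,8E)-5,9-dimethyl-2-(propan-2-yl)cyclodeca-4,8-diene-1,3-diyl diacetate
Conditions: Ac2O, pyridine, DMAP (cat.), CH2Cl2, rt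
Reagents that add atoms: acetic anhydride, CC(=O)OC(C)=O
Why: DMAP-catalysed acetylation installs both acetates of the target before any oxirane or aldehyde is present, and the C5 acetate deactivates the C6=C7 olefin for the next step.

Step 15
Reactants: 19 diene diacetate
Product: 20 (1R,2S,3R,4E,8E)-9-(hydroxymethyl)-5-methyl-2-(propan-2-yl)cyclodeca-4,8-diene-1,3-diyl diacetate (the 8,9-olefin now cis within the ring)
Conditions: SeO2 (cat.), t-BuOOH, CH2Cl2, 0 °C to rt
Reagents that add atoms: selenium dioxide, O=[Se]=O; tert-butyl hydroperoxide, CC(C)(C)OO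
Why: Riley allylic oxidation in its catalytic hydroperoxide variant should begin with an ene reaction at the electron-richer C10=C1 olefin (C6=C7 is deactivated by the allylic C5 acetate) and finish with a [2,3]-sigmatropic shift that hydroxylates the C1 methyl group and, as is known for (E,E)-germacradienes, returns the double bond with C9 trans to CH2OH, i.e. as the cis ring olefin needed for the oxirane.

Step 16
Reactants: 20 allylic alcohol
Product: 21 (1R,3R,4S,5R,6E,10R)-1-(hydroxymethyl)-7-methyl-4-(propan-2-yl)-11-oxabicyclo[8.1.0]undec-6-ene-3,5-diyl diacetate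
Conditions: Ti(OiPr)4, D-(−)-diethyl tartrate, t-BuOOH, 4 Å MS, CH2Cl2, −20 °C
Reagents that add atoms: tert-butyl hydroperoxide, CC(C)(C)OO
Why: Sharpless asymmetric epoxidation is hydroxyl-directed, so only the allylic alcohol olefin should react, and D-(−)-diethyl tartrate is the enantiomer that converts (E)-3-substituted allylic alcohols into (2R,3R)-epoxy alcohols, which corresponds to the (1R,10R) oxirane of 21 with syn addition giving the cis ring fusion.

Step 17
Reactants: 21 epoxy alcohol
Product: 22 (1S,3R,4S,5R,6E,10R)-1-formyl-7-methyl-4-(propan-2-yl)-11-oxabicyclo[8.1.0]undec-6-ene-3,5-diyl diacetate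
Conditions: (nPr4N)RuO4 (cat.), NMO, 4 Å MS, CH2Cl2, rt
Reagents that add atoms: none
Why: Ley–Griffith oxidation under neutral conditions should convert the primary epoxy alcohol into the α,β-epoxy aldehyde, which has no α-hydrogen and so cannot epimerise, leaving acetates, olefin and oxirane untouched.

**Compound list**

1 | (4S)-4-benzyl-3-(3-methylbutanoyl)-1,3-oxazolidin-2-one | CC(C)CC(=O)N1[C@@H](Cc2ccccc2)COC1=O | starting material
2 | 3-{[tert-butyl(diphenyl)silyl]oxy}propanal | O=CCCO[Si](c1ccccc1)(c1ccccc1)C(C)(C)C | starting material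
3 | dibutylboron (Z)-enolate of 1 | CCCCB(CCCC)O/C(=C\C(C)C)N1[C@@H](Cc2ccccc2)COC1=O | intermediate (not isolated)
4 | (4S)-4-benzyl-3-[(2S,3R)-5-{[tert-butyl(diphenyl)silyl]oxy}-3-hydroxy-2-(propan-2-yl)pentanoyl]-1,3-oxazolidin-2-one | O=C1OC[C@H](Cc2ccccc2)N1C(=O)[C@@H](C(C)C)[C@H](O)CCO[Si](c1ccccc1)(c1ccccc1)C(C)(C)C | intermediate
5 | (2S,3R)-5-{[tert-butyl(diphenyl)silyl]oxy}-3-hydroxy-N-methoxy-N-methyl-2-(propan-2-yl)pentanamide | CON(C)C(=O)[C@@H](C(C)C)[C@H](O)CCO[Si](c1ccccc1)(c1ccccc1)C(C)(C)C | intermediate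
6 | (5S,6R)-8-{[tert-butyl(diphenyl)silyl]oxy}-6-hydroxy-2-methyl-5-(propan-2-yl)oct-2-en-4-one | CC(C)=CC(=O)[C@@H](C(C)C)[C@H](O)CCO[Si](c1ccccc1)(c1ccccc1)C(C)(C)C | intermediate
7 | (3R,4S,5R)-1-{[tert-butyl(diphenyl)silyl]oxy}-7-methyl-4-(propan-2-yl)oct-6-ene-3,5-diol | CC(C)=C[C@@H](O)[C@@H](C(C)C)[C@H](O)CCO[Si](c1ccccc1)(c1ccccc1)C(C)(C)C | intermediate
8 | tert-butyl({(3R,4S,5R)-3,5-bis[(4-methoxyphenyl)methoxy]-7-methyl-4-(propan-2-yl)oct-6-en-1-yl}oxy)diphenylsilane | CC(C)=C[C@@H](OCc1ccc(OC)cc1)[C@@H](C(C)C)[C@H](OCc1ccc(OC)cc1)CCO[Si](c1ccccc1)(c1ccccc1)C(C)(C)C | intermediate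
9 | (3R,4S,5R)-3,5-bis[(4-methoxyphenyl)methoxy]-7-methyl-4-(propan-2-yl)oct-6-en-1-ol | CC(C)=C[C@@H](OCc1ccc(OC)cc1)[C@@H](C(C)C)[C@H](OCc1ccc(OC)cc1)CCO | intermediate
10 | (3R,4S,5R)-3,5-bis[(4-methoxyphenyl)methoxy]-7-methyl-4-(propan-2-yl)oct-6-enal | CC(C)=C[C@@H](OCc1ccc(OC)cc1)[C@@H](C(C)C)[C@H](OCc1ccc(OC)cc1)CC=O | intermediate
11 | (1S,2R,3S,4S,5R)-3,5-bis[(4-methoxyphenyl)methoxy]-4-(propan-2-yl)-2-(prop-1-en-2-yl)cyclohexan-1-ol (expected major carbinol epimer) | O[C@H]1C[C@@H](OCc2ccc(OC)cc2)[C@H](C(C)C)[C@H](OCc2ccc(OC)cc2)[C@@H]1C(C)=C | intermediate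
12 | (2S,3S,4S,5R)-3,5-bis[(4-methoxyphenyl)methoxy]-4-(propan-2-yl)-2-(prop-1-en-2-yl)cyclohexan-1-one | O=C1C[C@@H](OCc2ccc(OC)cc2)[C@H](C(C)C)[C@H](OCc2ccc(OC)cc2)[C@@H]1C(C)=C | intermediate
13 | (1S,2S,3S,4S,5R)-1-ethenyl-3,5-bis[(4-methoxyphenyl)methoxy]-4-(propan-2-yl)-2-(prop-1-en-2-yl)cyclohexan-1-ol | O[C@]1(C=C)C[C@@H](OCc2ccc(OC)cc2)[C@H](C(C)C)[C@H](OCc2ccc(OC)cc2)[C@@H]1C(C)=C | intermediate
14 | potassium (1S,2S,3S,4S,5R)-1-ethenyl-3,5-bis[(4-methoxyphenyl)methoxy]-4-(propan-2-yl)-2-(prop-1-en-2-yl)cyclohexan-1-olate | [K+].[O-][C@]1(C=C)C[C@@H](OCc2ccc(OC)cc2)[C@H](C(C)C)[C@H](OCc2ccc(OC)cc2)[C@@H]1C(C)=C | intermediate (not isolated)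
15 | potassium (1Z,5E,7R,8S,9R)-7,9-bis[(4-methoxyphenyl)methoxy]-5-methyl-8-(propan-2-yl)cyclodeca-1,5-dien-1-olate | COc1ccc(CO[C@@H]2/C=C(\C)CC/C=C(\[O-])C[C@@H](OCc3ccc(OC)cc3)[C@@H]2C(C)C)cc1.[K+] | intermediate (not isolated)
16 | (1Z,5E,7R,8S,9R)-7,9-bis[(4-methoxyphenyl)methoxy]-5-methyl-8-(propan-2-yl)cyclodeca-1,5-dien-1-yl trifluoromethanesulfonate | COc1ccc(CO[C@@H]2/C=C(\C)CC/C=C(\OS(=O)(=O)C(F)(F)F)C[C@@H](OCc3ccc(OC)cc3)[C@@H]2C(C)C)cc1 | intermediate
17 | 1,1'-{[(1R,2S,3R,4E,8E)-5,9-dimethyl-2-(propan-2-yl)cyclodeca-4,8-diene-1,3-diyl]bis(oxymethylene)}bis(4-methoxybenzene) | COc1ccc(CO[C@@H]2/C=C(\C)CC/C=C(\C)C[C@@H](OCc3ccc(OC)cc3)[C@@H]2C(C)C)cc1 | intermediate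
18 | (1R,2S,3R,4E,8E)-5,9-dimethyl-2-(propan-2-yl)cyclodeca-4,8-diene-1,3-diol | O[C@@H]1/C=C(\C)CC/C=C(\C)C[C@@H](O)[C@@H]1C(C)C | intermediate
19 | (1R,2S,3R,4E,8E)-5,9-dimethyl-2-(propan-2-yl)cyclodeca-4,8-diene-1,3-diyl diacetate | CC(=O)O[C@@H]1/C=C(\C)CC/C=C(\C)C[C@@H](OC(C)=O)[C@@H]1C(C)C | intermediate
20 | (1R,2S,3R,4E,8E)-9-(hydroxymethyl)-5-methyl-2-(propan-2-yl)cyclodeca-4,8-diene-1,3-diyl diacetate | CC(=O)O[C@@H]1/C=C(\C)CC/C=C(/CO)C[C@@H](OC(C)=O)[C@@H]1C(C)C | intermediate
21 | (1R,3R,4S,5R,6E,10R)-1-(hydroxymethyl)-7-methyl-4-(propan-2-yl)-11-oxabicyclo[8.1.0]undec-6-ene-3,5-diyl diacetate | CC(=O)O[C@@H]1/C=C(\C)CC[C@H]2O[C@@]2(CO)C[C@@H](OC(C)=O)[C@@H]1C(C)C | intermediate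
22 | (1S,3R,4S,5R,6E,10R)-1-formyl-7-methyl-4-(propan-2-yl)-11-oxabicyclo[8.1.0]undec-6-ene-3,5-diyl diacetate | CC(=O)O[C@@H]1/C=C(\C)CC[C@H]2O[C@@]2(C=O)C[C@@H](OC(C)=O)[C@@H]1C(C)C | target

Total step count: 17. Longest linear sequence: 17 steps (1 to 22).

**Steps most likely to fail**

Step 15. The allylic oxidation may lose site selectivity (attack at the ring CH2 next to C1 or at the acetate-flanked C6=C7 olefin), over-oxidise to the enal, trigger acid-promoted transannular cyclisation of the 1,5-diene, or fail to turn the olefin geometry. The fallback sets out from 19 and comes back at 20, and replaces direct C–H oxidation by an epoxide detour. One equivalent of mCPBA (NaHCO3, CH2Cl2, −20 °C) should epoxidise only the electron-richer olefin remote from the acetates to give the trans-epoxide (1R,2S,3R,4E)-8,9-epoxy-5,9-dimethyl-2-(propan-2-yl)cyclodec-4-ene-1,3-diyl diacetate F1. The hindered amide base Et2AlN(C9H18) (diethylaluminium 2,2,6,6-tetramethylpiperidide, toluene, 0 °C) should then open it by proton abstraction from the methyl group to the exocyclic secondary allylic alcohol (1R,2S,3R,4E)-8-hydroxy-5-methyl-9-methylidene-2-(propan-2-yl)cyclodec-4-ene-1,3-diyl diacetate F2. A catalytic amount of Ph3SiOReO3 finally effects the 1,3-transposition of the hydroxyl to the thermodynamically preferred primary alcohol on a trisubstituted olefin, which in the ten-membered ring should be the cis ring olefin 20. Either face of epoxidation converges on the same product.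

Step 11. Proton transfer within enolate 15 towards C2 followed by β-elimination of the C3 ether, or incomplete O-sulfonylation, may erode the regiodefined triflate. The fallback sets out from 13 and comes back at 16, and separates the ring expansion from the triflation. The rearranged enolate is quenched at −78 °C with Me3SiCl/Et3N, a much faster O-capture, and isolated as the trimethylsilyl enol ether {[(1Z,5E,7R,8S,9R)-7,9-bis[(4-methoxyphenyl)methoxy]-5-methyl-8-(propan-2-yl)cyclodeca-1,5-dien-1-yl]oxy}trimethylsilane F3. MeLi (THF, −78 °C) then releases the same enolate as its crown-free lithium enolate F4 (not isolated), which is far less prone to proton transfer, and Comins' reagent converts it into 16.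

Step 16. Facial selectivity may be poor if the conformational bias of the ten-membered ring opposes the tartrate, and slow epoxidation of the ring-embedded trisubstituted olefin may allow transannular opening of the product. The fallback sets out from 20 and comes back at 22, and changes from directed electrophilic to nucleophilic epoxidation. MnO2 (CH2Cl2) oxidises the allylic alcohol to the enal (1R,2S,3R,4E,8E)-9-formyl-5-methyl-2-(propan-2-yl)cyclodeca-4,8-diene-1,3-diyl diacetate F5. Aqueous H2O2 with a cinchona-derived chiral primary amine salt (iminium activation of α-branched enals, catalyst enantiomer chosen for the C1/C10 sense of 22) should then give the epoxy aldehyde 22 directly.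

**Further compounds**

F1 | step 15 | (1R,2S,3R,4E)-8,9-epoxy-5,9-dimethyl-2-(propan-2-yl)cyclodec-4-ene-1,3-diyl diacetate (trans-oxirane, one of the two faces drawn) | CC(=O)O[C@@H]1/C=C(\C)CC[C@@H]2O[C@@]2(C)C[C@@H](OC(C)=O)[C@@H]1C(C)C
F2 | step 15 | (1R,2S,3R,4E)-8-hydroxy-5-methyl-9-methylidene-2-(propan-2-yl)cyclodec-4-ene-1,3-diyl diacetate (C8 epimer from the face drawn for F1) | CC(=O)O[C@@H]1/C=C(\C)CC[C@H](O)C(=C)C[C@@H](OC(C)=O)[C@@H]1C(C)C
F3 | step 11 | {[(1Z,5E,7R,8S,9R)-7,9-bis[(4-methoxyphenyl)methoxy]-5-methyl-8-(propan-2-yl)cyclodeca-1,5-dien-1-yl]oxy}trimethylsilane | COc1ccc(CO[C@@H]2/C=C(\C)CC/C=C(\O[Si](C)(C)C)C[C@@H](OCc3ccc(OC)cc3)[C@@H]2C(C)C)cc1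
F4 | step 11 | lithium (1Z,5E,7R,8S,9R)-7,9-bis[(4-methoxyphenyl)methoxy]-5-methyl-8-(propan-2-yl)cyclodeca-1,5-dien-1-olate | COc1ccc(CO[C@@H]2/C=C(\C)CC/C=C(\[O-])C[C@@H](OCc3ccc(OC)cc3)[C@@H]2C(C)C)cc1.[Li+]
F5 | step 16 | (1R,2S,3R,4E,8E)-9-formyl-5-methyl-2-(propan-2-yl)cyclodeca-4,8-diene-1,3-diyl diacetate | CC(=O)O[C@@H]1/C=C(\C)CC/C=C(/C=O)C[C@@H](OC(C)=O)[C@@H]1C(C)C
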